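**Plan**

- Retrosynthesis: the C9′–O ester bond is cut first (p-coumaric acid). Then C1–C1′ (ring C, a guaiacol unit bonded para to its OH) and C2–C9′ (formaldehyde) are cut together across one styrene bond of ring B. The resulting dihydronaphthalene is cut at C1–C8a (Friedel–Crafts acylation) and C2–C3 (enolate alkylation), back to ferulic acid and tert-butyl bromoacetate.
- Enabling feature: in ring B the carbon that bears the acylated CH2O arm (C2) is next to C1, which bears ring C and is benzylic on ring A, para to the C6 methoxy group. A C1=C2 styrene can therefore take up CH2O at C2 and guaiacol at C1.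
- Forward order: the ferulic side chain is extended (C2–C3 bond), ring B is closed by acylation, the ketone is turned into the C1=C2 alkene, the two-bond hydroxymethyl-arylation follows, then esterification and ether cleavage.
- Stereochemistry: C3 comes from an (S)-4-benzyloxazolidinone-controlled alkylation. C2 and C1 are relayed from C3 in the key step (each new group anti to its neighbour: 2,3-trans, 1,2-trans). The E alkene arrives intact with p-coumaric acid.

Key step: step 9

Numbering and ring letters: ring A is the aromatic ring of the tetralin (C4a, C5–C8, C8a; OMe on C6, oxygen on C7), ring B is C1–C4 with C4a/C8a, ring C is the aryl group on C1; C9′ is the CH2O on C2 and C9 the CH2O on C3.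

Remark on the chemistry: in the alkene precursor the methoxy group is on C6 (para to C8a) and the protected oxygen on C7, as the target requires (C7 and C6 in systematic 1,2-dihydronaphthalene numbering). The C7 phenol is carried as an isopropyl ether and C9–OH as a benzyl ether; both resist the Brønsted acids of steps 7–9 and both fall to BCl3 at the end.

**Route**

Step 1
Reactants: 1 ferulic acid
Product: 3 (E)-O-isopropylferulic acid, via isopropyl ester 2 (not isolated)
Conditions: i-PrBr, K2CO3, DMF, 70 °C; then aq. NaOH, MeOH, 60 °C; aq. HCl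
Reagents that add atoms: 2-bromopropane, CC(C)Br; sodium hydroxide, [Na+].[OH-] (its oxygen replaces the isopropoxy oxygen of 2)
Why: Williamson ether synthesis on the phenoxide (the carboxylate is esterified alongside and the ester is then saponified) installs an aryl isopropyl ether that withstands the Brønsted acids of steps 7 to 9 and is cleavable by BCl3 at the end.

Step 2
Reactants: 3 (E)-O-isopropylferulic acid
Product: 4 O-isopropyl-dihydroferulic acid
Conditions: H2 (1 atm), Pd/C (10 % palladium on carbon), EtOAc, rt
Reagents that add atoms: none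
Why: Heterogeneous catalytic hydrogenation saturates the conjugated C=C while the aryl isopropyl ether, unlike a benzyl ether, is inert to hydrogenolysis.

Step 3
Reactants: 4 O-isopropyl-dihydroferulic acid; 5 (S)-4-benzyl-1,3-oxazolidin-2-one
Product: 7 (S)-4-benzyl-3-[3-(4-isopropoxy-3-methoxyphenyl)propanoyl]-1,3-oxazolidin-2-one, via mixed pivalic anhydride 6 (not isolated)
Conditions: t-BuCOCl, Et3N, THF, −20 °C; then 5, LiCl, −20 °C → rt
Reagents that add atoms: (S)-4-benzyl-1,3-oxazolidin-2-one 5, O=C1N[C@@H](Cc2ccccc2)CO1; pivaloyl chloride, CC(C)(C)C(Cl)=O (its atoms are held only in 6)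
Why: N-Acylation of the oxazolidinone through a mixed pivalic anhydride, with LiCl making the N–H acidic enough for Et3N, is the standard way to attach this auxiliary and occurs at the less hindered, non-pivaloyl carbonyl.

Step 4
Reactants: 7 N-acyl oxazolidinone; 8 tert-butyl bromoacetate
Product: 10 (R)-alkylated imide (tert-butyl succinate half-ester bearing the arylmethyl group), via sodium enolate 9 (not isolated)
Conditions: NaN(SiMe3)2, THF, −78 °C; then 8, −78 → −40 °C
Reagents that add atoms: tert-butyl bromoacetate 8, CC(C)(C)OC(=O)CBr; NaN(SiMe3)2, C[Si](C)(C)[N-][Si](C)(C)C.[Na+] (its sodium is held only in 9)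
Why: Evans asymmetric alkylation: the chelated (Z)-sodium enolate 9 is alkylated by the reactive α-bromo ester on the face away from the C4 benzyl group of the (S)-auxiliary, which sets the future C3 as R.

Step 5
Reactants: 10 (R)-alkylated imide
Product: 11 tert-butyl (R)-4-hydroxy-3-(4-isopropoxy-3-methoxybenzyl)butanoate
Conditions: LiBH4, MeOH (1.5 equiv), THF, 0 °C
Reagents that add atoms: none
Why: Reductive removal of the auxiliary with LiBH4 (imide reduction) gives the primary alcohol that becomes C9 while the hindered tert-butyl ester is not reduced at 0 °C, and the stereocentre, which is never enolised, keeps its configuration.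

Step 6
Reactants: 11 (R)-hydroxy tert-butyl ester
Product: 12 tert-butyl (R)-4-(benzyloxy)-3-(4-isopropoxy-3-methoxybenzyl)butanoate
Conditions: BnBr, Ag2O, 4 Å MS, CH2Cl2, rt, dark
Reagents that add atoms: benzyl bromide, BrCc1ccccc1
Why: Ag2O-mediated Williamson-type O-benzylation runs under essentially neutral conditions without a free alkoxide, so the γ-hydroxy ester is etherified instead of closing to the lactone, and the alkyl benzyl ether keeps C9 masked and distinguishable from C9′ to the end.

Step 7
Reactants: 12 (R)-benzyloxy tert-butyl ester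
Product: 15 (R)-3-(benzyloxymethyl)-7-isopropoxy-6-methoxy-3,4-dihydronaphthalen-1(2H)-one, via carboxylic acid 13 (not isolated), via acyl trifluoroacetate 14 (not isolated)
Conditions: CF3CO2H, CH2Cl2, rt; evaporate; then (CF3CO)2O, CH2Cl2, 0 °C → rt
Reagents that add atoms: trifluoroacetic anhydride, O=C(OC(=O)C(F)(F)F)C(F)(F)F (its atoms are held only in 14)
Why: Acidolysis of the tert-butyl ester followed by intramolecular Friedel–Crafts acylation through the mixed trifluoroacetic anhydride closes ring B as a six-membered ketone at the ring A carbon para to the methoxy group, the more activated and less hindered of the two positions ortho to the side chain, and leaves C3 untouched.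

Step 8
Reactants: 15 (R)-tetralone
Product: 17 (R)-3-(benzyloxymethyl)-7-isopropoxy-6-methoxy-3,4-dihydronaphthalene (C1=C2 alkene), via tetralol 16 (not isolated)
Conditions: NaBH4, MeOH–THF, 0 °C; then TsOH·H2O (cat.), toluene, 60 °C
Reagents that add atoms: none
Why: Borohydride reduction of the aryl ketone and acid-catalysed E1 dehydration of the resulting p-methoxybenzylic alcohol, whose only β-hydrogens are on C2, give the conjugated C1=C2 alkene without involving C3.

Step 9
Reactants: 17 (R)-dihydronaphthalene; 18 formaldehyde (charged as paraformaldehyde); 19 guaiacol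
Product: 22 [(1S,2R,3R)-3-(benzyloxymethyl)-1-(4-hydroxy-3-methoxyphenyl)-7-isopropoxy-6-methoxy-1,2,3,4-tetrahydronaphthalen-2-yl]methanol, via fused 1,3-dioxane 20 (not isolated), via C9′ hemiformal 21 (not isolated)
Conditions: (CH2O)n (2.5 equiv CH2O), CF3SO3H (10 mol %), (CF3)2CHOH, 0 °C, slow addition of 17; then 19 (8 equiv), 0 °C → rt; aq. NaHCO3
Reagents that add atoms: formaldehyde 18, C=O; guaiacol 19, COc1ccccc1O
Why: Proposed new method: protonated formaldehyde should add to C2 of the C1=C2 styrene because the charge then sits on C1, benzylic and para to the C6 methoxy group, and a second formaldehyde closes the cation to the 4-aryl-1,3-dioxane 20 by oxygen capture (a transient six-membered acetal ring; no ring of the product is closed in this step). In the same acid the benzylic C1–O bond of 20 should re-ionise and guaiacol should attack C1 through the carbon para to its free hydroxyl, giving hemiformal 21, which sheds formaldehyde on work-up. The closest known reaction types are the Prins synthesis of 4-aryl-1,3-dioxanes from styrenes and formaldehyde and the Friedel–Crafts benzylation of phenols by benzylic ethers or alcohols in acidic fluoroalcohol; their union on one alkene as a net anti hydroxymethyl-arylation is what is new. C2 is set by substrate control, the electrophile approaching anti to the C3 benzyloxymethyl arm, and C1 is set by the new C2 arm, which sends the arene to the opposite face and so to the 1,2-trans-2,3-trans isomer with all three groups pseudoequatorial, which is also the thermodynamically preferred one. The step needs Markovnikov regioselectivity (secured by the p-methoxy-stabilised C1 cation), para selectivity on guaiacol (secured by its free OH), and suppression of styrene dimerisation and phenol hydroxymethylation. For the last two, 17 is added slowly to excess formaldehyde and guaiacol enters in large excess only after the Prins stage, where it also scavenges the formaldehyde released from 21.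

Step 10
Reactants: 22 aryltetralin alcohol; 23 (E)-p-coumaric acid
Product: 24 C9′ (E)-p-coumarate of 22
Conditions: PPh3, DIAD, THF, 0 °C → rt
Reagents that add atoms: (E)-p-coumaric acid 23, OC(=O)/C=C/c1ccc(O)cc1
Why: Mitsunobu esterification activates only the primary C9′ alcohol as its alkoxyphosphonium ion, and the carboxylic acid, far more acidic than either phenol, is the pronucleophile that is deprotonated and alkylated, so both phenols stay free and no stereocentre is touched.

Step 11
Reactants: 24 protected coumarate
Product: 25 target, [(1S,2R,3R)-7-hydroxy-1-(4-hydroxy-3-methoxyphenyl)-3-(hydroxymethyl)-6-methoxy-1,2,3,4-tetrahydronaphthalen-2-yl]methyl (E)-3-(4-hydroxyphenyl)prop-2-enoate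
Conditions: BCl3, C6HMe5, CH2Cl2, −78 → 0 °C; then CHCl3–MeOH, aqueous work-up
Reagents that add atoms: none
Why: Lewis-acid ether cleavage by BCl3 removes the primary benzyl ether and the secondary-alkyl aryl ether while pentamethylbenzene traps the benzyl cation as a non-basic scavenger, and the aryl methyl ethers, the ester and the E alkene are left intact at or below 0 °C.

**Compound list**

1 | ferulic acid, (E)-3-(4-hydroxy-3-methoxyphenyl)prop-2-enoic acid | COc1cc(/C=C/C(O)=O)ccc1O | starting material
2 | propan-2-yl (E)-3-[3-methoxy-4-(propan-2-yloxy)phenyl]prop-2-enoate | COc1cc(/C=C/C(=O)OC(C)C)ccc1OC(C)C | intermediate (not isolated)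
3 | (E)-3-[3-methoxy-4-(propan-2-yloxy)phenyl]prop-2-enoic acid | COc1cc(/C=C/C(O)=O)ccc1OC(C)C | intermediate
4 | 3-[3-methoxy-4-(propan-2-yloxy)phenyl]propanoic acid | COc1cc(CCC(O)=O)ccc1OC(C)C | intermediate
5 | (S)-4-benzyl-1,3-oxazolidin-2-one | O=C1N[C@@H](Cc2ccccc2)CO1 | starting material
6 | mixed anhydride of 4 and pivalic acid | COc1cc(CCC(=O)OC(=O)C(C)(C)C)ccc1OC(C)C | intermediate (not isolated)
7 | (4S)-4-benzyl-3-{3-[3-methoxy-4-(propan-2-yloxy)phenyl]propanoyl}-1,3-oxazolidin-2-one | COc1cc(CCC(=O)N2[C@@H](Cc3ccccc3)COC2=O)ccc1OC(C)C | intermediate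
8 | tert-butyl bromoacetate | CC(C)(C)OC(=O)CBr | starting material
9 | sodium (Z)-enolate of 7 | COc1cc(C/C=C(\[O-])N2[C@@H](Cc3ccccc3)COC2=O)ccc1OC(C)C.[Na+] | intermediate (not isolated)
10 | tert-butyl (3R)-4-[(4S)-4-benzyl-2-oxo-1,3-oxazolidin-3-yl]-3-{[3-methoxy-4-(propan-2-yloxy)phenyl]methyl}-4-oxobutanoate | COc1cc(C[C@H](CC(=O)OC(C)(C)C)C(=O)N2[C@@H](Cc3ccccc3)COC2=O)ccc1OC(C)C | intermediate
11 | tert-butyl (3R)-4-hydroxy-3-{[3-methoxy-4-(propan-2-yloxy)phenyl]methyl}butanoate | COc1cc(C[C@H](CC(=O)OC(C)(C)C)CO)ccc1OC(C)C | intermediate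
12 | tert-butyl (3R)-4-(benzyloxy)-3-{[3-methoxy-4-(propan-2-yloxy)phenyl]methyl}butanoate | COc1cc(C[C@H](CC(=O)OC(C)(C)C)COCc2ccccc2)ccc1OC(C)C | intermediate
13 | (3R)-4-(benzyloxy)-3-{[3-methoxy-4-(propan-2-yloxy)phenyl]methyl}butanoic acid | COc1cc(C[C@H](CC(O)=O)COCc2ccccc2)ccc1OC(C)C | intermediate (not isolated)
14 | mixed anhydride of 13 and trifluoroacetic acid | COc1cc(C[C@H](CC(=O)OC(=O)C(F)(F)F)COCc2ccccc2)ccc1OC(C)C | intermediate (not isolated)
15 | (3R)-3-[(benzyloxy)methyl]-6-methoxy-7-(propan-2-yloxy)-3,4-dihydronaphthalen-1(2H)-one | COc1cc2C[C@@H](COCc3ccccc3)CC(=O)c2cc1OC(C)C | intermediate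
16 | (3R)-3-[(benzyloxy)methyl]-6-methoxy-7-(propan-2-yloxy)-1,2,3,4-tetrahydronaphthalen-1-ol, both C1 epimers | COc1cc2C[C@@H](COCc3ccccc3)CC(O)c2cc1OC(C)C | intermediate (not isolated)
17 | (2R)-2-[(benzyloxy)methyl]-7-methoxy-6-(propan-2-yloxy)-1,2-dihydronaphthalene; in target numbering the C1=C2 alkene with (3R)-CH2OBn, 6-OMe, 7-O-iPr | COc1cc2C[C@@H](COCc3ccccc3)C=Cc2cc1OC(C)C | intermediate (key-step precursor)
18 | formaldehyde (from paraformaldehyde) | C=O | starting material
19 | guaiacol, 2-methoxyphenol | COc1ccccc1O | starting material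
20 | Prins adduct: tetralin of 17 with a –CH2–O–CH2–O– bridge from C2 (carbon end) to C1 (oxygen end), (2R,3R), C1 epimers | COc1cc2C[C@@H](COCc3ccccc3)[C@@H]3COCOC3c2cc1OC(C)C | intermediate (not isolated)
21 | (1S,2R,3R)-hemiformal of 22 at C9′ (C9′–O–CH2–OH) | COc1cc([C@H]2c3cc(OC(C)C)c(OC)cc3C[C@@H](COCc3ccccc3)[C@@H]2COCO)ccc1O | intermediate (not isolated)
22 | [(1S,2R,3R)-3-[(benzyloxy)methyl]-1-(4-hydroxy-3-methoxyphenyl)-6-methoxy-7-(propan-2-yloxy)-1,2,3,4-tetrahydronaphthalen-2-yl]methanol | COc1cc([C@H]2c3cc(OC(C)C)c(OC)cc3C[C@@H](COCc3ccccc3)[C@@H]2CO)ccc1O | intermediate (key-step product)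
23 | (E)-p-coumaric acid | OC(=O)/C=C/c1ccc(O)cc1 | starting material
24 | [(1S,2R,3R)-3-[(benzyloxy)methyl]-1-(4-hydroxy-3-methoxyphenyl)-6-methoxy-7-(propan-2-yloxy)-1,2,3,4-tetrahydronaphthalen-2-yl]methyl (E)-3-(4-hydroxyphenyl)prop-2-enoate | COc1cc([C@H]2c3cc(OC(C)C)c(OC)cc3C[C@@H](COCc3ccccc3)[C@@H]2COC(=O)/C=C/c2ccc(O)cc2)ccc1O | intermediate
25 | [(1S,2R,3R)-7-hydroxy-1-(4-hydroxy-3-methoxyphenyl)-3-(hydroxymethyl)-6-methoxy-1,2,3,4-tetrahydronaphthalen-2-yl]methyl (E)-3-(4-hydroxyphenyl)prop-2-enoate | COc1cc([C@H]2c3cc(O)c(OC)cc3C[C@@H](CO)[C@@H]2COC(=O)/C=C/c2ccc(O)cc2)ccc1O | target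

**Step count**

Total: 11 steps. Longest linear sequence: 11 steps (1 → 25); the other building blocks (5, 8, 18, 19, 23) are used as purchased.

**Steps most likely to fail**

Step 9 (new method). Several processes could defeat it:
- weak facial discrimination at C2, because formaldehyde is a small electrophile;
- erosion of the C2 configuration by proton loss from the C1 cation and reprotonation;
- cationic dimerisation of the electron-rich styrene;
- arylation para to the methoxy group of guaiacol instead of para to its hydroxyl;
- capture of the C1 cation by the C9 ether oxygen with loss of benzyl.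

The fallback uses only known reaction types; it sets out from tetralone 15 and returns at 22. Deprotonation with LiN(iPr)2 in THF at −78 °C should give the lithium enolate F1. Monomeric formaldehyde 18 should hydroxymethylate it at C2 to the trans-2-(hydroxymethyl) ketone F2; this centre is α to the ketone and can equilibrate to the diequatorial isomer. NaBH4 in MeOH should give the 1,3-diol F3 as C1 epimers. CF3SO3H (cat.) in (CF3)2CHOH with excess guaiacol 19 should then ionise the benzylic alcohol and deliver 22 by Friedel–Crafts alkylation of the phenol, trans to the C2 arm.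

Step 10. The alkoxyphosphonium ion could O-alkylate a phenol once the acid is depleted, displacement at the β-branched C9′ could be sluggish, or the C9 ether oxygen could displace the leaving group with loss of benzyl. The fallback replaces alcohol activation by acid activation of fully protected partners; it sets out from 22 and returns at target 25. K2CO3/BnBr in acetone should benzylate only the phenol to give the aryl benzyl ether F4. Carbodiimide coupling (EDC·HCl, DMAP, CH2Cl2) with commercial (E)-4-(benzyloxy)cinnamic acid should give the fully protected ester F5. BCl3/C6HMe5 (CH2Cl2, −78 → 0 °C) should then remove the three benzyl groups and the isopropyl group to give 25.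

Step 7. The tert-butyl cation released during acidolysis could alkylate the electron-rich ring A, and the γ-benzyloxy oxygen could capture the activated acyl group, ending in lactonisation with loss of the benzyl group. The fallback closes ring B at the aldehyde oxidation level; it sets out from 12 and returns at 17. iBu2AlH in CH2Cl2 at −78 °C should reduce the tert-butyl ester to the aldehyde F6. TsOH (cat.) in toluene should then effect cyclodehydration (intramolecular Friedel–Crafts hydroxyalkylation to tetralol 16, then loss of water) to give 17 directly, bypassing the tetralone and step 8.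

**Further compounds**

F1 | step 9 | lithium enolate of tetralone 15 | COc1cc2C[C@@H](COCc3ccccc3)C=C([O-])c2cc1OC(C)C.[Li+]
F2 | step 9 | (2R,3R)-3-[(benzyloxy)methyl]-2-(hydroxymethyl)-6-methoxy-7-(propan-2-yloxy)-3,4-dihydronaphthalen-1(2H)-one | COc1cc2C[C@@H](COCc3ccccc3)[C@H](CO)C(=O)c2cc1OC(C)C
F3 | step 9 | (2R,3R)-3-[(benzyloxy)methyl]-2-(hydroxymethyl)-6-methoxy-7-(propan-2-yloxy)-1,2,3,4-tetrahydronaphthalen-1-ol, both C1 epimers | COc1cc2C[C@@H](COCc3ccccc3)[C@H](CO)C(O)c2cc1OC(C)C
F4 | step 10 | [(1S,2R,3R)-1-[4-(benzyloxy)-3-methoxyphenyl]-3-[(benzyloxy)methyl]-6-methoxy-7-(propan-2-yloxy)-1,2,3,4-tetrahydronaphthalen-2-yl]methanol | COc1cc([C@H]2c3cc(OC(C)C)c(OC)cc3C[C@@H](COCc3ccccc3)[C@@H]2CO)ccc1OCc1ccccc1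
F5 | step 10 | [(1S,2R,3R)-1-[4-(benzyloxy)-3-methoxyphenyl]-3-[(benzyloxy)methyl]-6-methoxy-7-(propan-2-yloxy)-1,2,3,4-tetrahydronaphthalen-2-yl]methyl (E)-3-[4-(benzyloxy)phenyl]prop-2-enoate | COc1cc([C@H]2c3cc(OC(C)C)c(OC)cc3C[C@@H](COCc3ccccc3)[C@@H]2COC(=O)/C=C/c2ccc(OCc3ccccc3)cc2)ccc1OCc1ccccc1
F6 | step 7 | (3R)-4-(benzyloxy)-3-{[3-methoxy-4-(propan-2-yloxy)phenyl]methyl}butanal | COc1cc(C[C@H](CC=O)COCc2ccccc2)ccc1OC(C)C
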